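**Remark on the chemistry (assumption):** the SMILES is read as (2S,3R,4S,5S) at the oxolane and (7′S,8′R), erythro, in the side chain. The catalyst enantiomer in step 8 is assigned from the accepted transition-state model for phosphoric-acid allylboration, recalled rather than checked; if the sense is opposite, the antipodal acid is used. 4-Iodo-2-methoxyphenol and (Z)-2-bromobut-2-ene are taken as catalogue compounds.

## Analysis of the target

The target 22 is a sesquineolignan built on one saturated ring, a 2,5-diaryl-3,4-dimethyloxolane (O1, C2–C5). C2 carries a free guaiacyl ring (ring A). C5 carries a second guaiacyl ring (ring B) whose para oxygen is etherified with an erythro 1-aryl-1-hydroxypropan-2-yl unit (carbinol C7′, ether carbon C8′, ring C).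

In the oxolane, ring A, the C3 methyl and the C4 methyl are all cis, and ring B at C5 is trans to them. The all-cis triad C2/C3/C4 is the contra-thermodynamic part of the molecule. The side chain adds two more stereocentres with the anti (erythro) relation, and there is no symmetry to exploit.

All three benzylic carbons (C2, C5, C7′) sit para to an oxygen. Acid or oxidants ionise them to quinone-methide-type cations, which leads to epimerisation at C2, ring opening, or Friedel–Crafts closure to an aryltetralin. Rings A and C are identical free guaiacols that must stay distinct from ring B.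

The feature this route is built on: C5–H is the only benzylic hydrogen that lies para to an alkyl ether oxygen (the C8′–O oxygen on ring B). The para oxygens of rings A and C are phenols and can be masked as acyl esters. C5 then becomes the single position a hydride-abstracting quinone can attack, so the oxolane can be closed last, by C–H functionalisation on an acyclic precursor that already carries the whole side chain.

## Retrosynthetic reasoning

**22 from 21.** The last operation removes two aryl pivalates. These esters are not only protection: as poor donors they switch off benzylic ionisation at C2 and C7′ in every preceding step. One mild, basic transesterification unveils both phenols without touching any benzylic C–O bond.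

**21 from 19 (key disconnection, O1–C5).** The oxolane is cut at O1–C5 to give the acyclic seco-alcohol 19, in which C5 is a plain methylene. The cut is placed here and not at O1–C2 because C5 is the centre whose required configuration (trans to everything) is also the one the ring prefers. It can therefore be formed last through a planar cation and still come out right. C2, the contra-thermodynamic centre, is never ionised. The forward reaction must remove hydride from C5 only, close the ring through the C2 hydroxyl, and place ring B trans. What is gained: no oxygen function is ever needed at C5, so ring B can be attached by a simple sp3–sp2 coupling with its side chain already in place.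

**19 from 17 and 9 (C5–ring B bond, C4–H bond).** Cutting the bond between the C5 methylene and ring B gives aryl bromide 9 and the 1,1-disubstituted alkene 17. In the forward direction a dialkylborane adds across the alkene and the resulting primary alkylborane 18 is cross-coupled with 9. This one operation joins the two halves and sets C4 from the neighbouring C3 stereocentre by allylic strain.

**17 from 11 and 16 (C2–C3 bond).** The homoallylic alcohol 17 is cut between C2 and C3 into aldehyde 11 and the Z-configured allylboronate 16. A chiral-acid-catalysed allylboration through a closed chair sets both C2 and C3 (syn) in absolute terms. The 2-methyl group of 16 supplies the future C4 methyl.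

**9 from 8, and 8 from 4 and 6.** The carbinol C7′ is traced back to ketone 8, so that a chelate between the ketone oxygen and the C8′ ether oxygen can direct hydride to the erythro isomer. Ketone 8 is cut at the C7′–ring C bond into Weinreb amide 4 and aryl iodide 6, joined through arylmagnesium 7.

**4 from 3, and 3 from 1 and 2.** The C8′–O bond is made with inversion from phenol 1 and the lactate 2, which takes the C8′ configuration from the chiral pool.

**Supporting cuts.** Boronate 16 comes from vinyl bromide 12 and halomethylboronate 13 (via 14 and 15) with retention of alkene geometry. 11 and 6 are the pivalates of 10 and 5.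

## Alternatives that were turned down

**Alternative 1:** the textbook route, disconnecting C2–H and, one step earlier, the C2–ring A bond. A ring-A aryllithium adds to lactone A1 to give hemiketal A2. Lewis acid and a hydride source then reduce the cyclic oxocarbenium ion anti to the C3 methyl, giving the 2,3-cis-3,4-cis-4,5-trans core A3. Ring B is then deprotected, alkylated with a lactate-derived α-sulfonyloxy ketone and reduced. It was turned down on step economy and because it is the route drawn first. A1 alone needs five to six steps for its three contiguous centres. The side chain cannot survive aryllithium and Lewis acid/hydride steps, so it must be built on after ring formation in four further linear steps, with orthogonal protection of two almost identical guaiacols. The longest linear sequence would be about twice that of the present route.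

**Alternative 2:** dearomatisation, making all four ring C–H bonds at once. Hydrogenation of the tetrasubstituted furan A4 would give the all-cis oxolane A5, followed by epimerisation at C5. The two faces of A4 differ only through para substituents on rings A and B and through the remote side-chain centres, several bonds from the furan. Neither a catalyst nor the substrate can tell them apart, so A5 would form with an equal amount of the diastereomer having the mirror-image core. A tetrasubstituted, doubly aryl-conjugated furan also needs forcing conditions under which the benzylic C–O bonds it creates are hydrogenolysed. At best half the material is lost and an extra epimerisation is still needed.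

**Alternative 3:** a (3+2) cycloaddition forming C2–C3 and C4–C5. Carbonyl ylide A7, from thermal or photochemical C–C cleavage of the trans-diaryl epoxide A6, would add to (Z)-but-2-ene A8. This delivers the ring with all substituents in one step on paper. However, A8 is an unactivated, electron-rich, gaseous dipolarophile and A7 is an electron-rich ylide, so the frontier-orbital gap is large. Reclosure of A7 and fragmentation to aldehyde and carbene will outrun cycloaddition. The ylide geometry (which fixes 2,5-trans), the endo/exo choice (which fixes C2/C3) and the face of attack (which fixes absolute configuration) have no control element. The outcome would be a racemic mixture of core isomers.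

Key step: step 10

## Route

Step 1
Reactants: 1 4-bromo-2-methoxyphenol; 2 ethyl (S)-lactate
Product: 3 ethyl (2R)-2-(4-bromo-2-methoxyphenoxy)propanoate
Conditions: PPh3, DIAD, THF, 0 °C to rt
Reagents that add atoms: none
Why: Mitsunobu etherification; the phenol displaces the activated lactate oxygen by SN2 with inversion, turning the (S) centre of 2 into the (R) ether carbon that becomes C8′.

Step 2
Reactants: 3 ethyl (2R)-2-(4-bromo-2-methoxyphenoxy)propanoate
Product: 4 (2R)-2-(4-bromo-2-methoxyphenoxy)-N-methoxy-N-methylpropanamide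
Conditions: MeNH(OMe)·HCl, i-PrMgCl, THF, −20 °C
Reagents that add atoms: N,O-dimethylhydroxylamine hydrochloride, CNOC.Cl
Why: Weinreb amide formation by aminolysis of the ester with the magnesium amide made in the flask; the low temperature should keep the α-aryloxy centre and the aryl bromide intact.

Step 3
Reactants: 5 4-iodo-2-methoxyphenol
Product: 6 4-iodo-2-methoxyphenyl 2,2-dimethylpropanoate
Conditions: PivCl, Et3N, DMAP (cat.), CH2Cl2, 0 °C to rt
Reagents that add atoms: pivaloyl chloride, CC(C)(C)C(=O)Cl
Why: O-acylation of the phenol; the hindered, electron-poor pivalate tolerates a low-temperature Grignard reagent and later makes ring C a poor donor toward C7′.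

Step 4
Reactants: 6 4-iodo-2-methoxyphenyl 2,2-dimethylpropanoate; 4 (2R)-2-(4-bromo-2-methoxyphenoxy)-N-methoxy-N-methylpropanamide
Product: 8 4-[(2R)-2-(4-bromo-2-methoxyphenoxy)propanoyl]-2-methoxyphenyl 2,2-dimethylpropanoate, via arylmagnesium chloride 7 (not isolated)
Conditions: i-PrMgCl·LiCl, THF, −20 °C; then 4, −20 to 0 °C; aq. NH4Cl
Reagents that add atoms: none
Why: iodine–magnesium exchange gives a functionalised aryl Grignard that leaves the hindered pivalate alone; acylation by the Weinreb amide stops at the ketone because the chelated tetrahedral adduct persists until the quench, and the aryl bromide of 4 does not exchange at this temperature.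

Step 5
Reactants: 8 4-[(2R)-2-(4-bromo-2-methoxyphenoxy)propanoyl]-2-methoxyphenyl 2,2-dimethylpropanoate
Product: 9 4-[(1S,2R)-2-(4-bromo-2-methoxyphenoxy)-1-hydroxypropyl]-2-methoxyphenyl 2,2-dimethylpropanoate
Conditions: Zn(BH4)2, Et2O, −30 to 0 °C
Reagents that add atoms: none
Why: chelation-controlled (Cram-chelate) ketone reduction; zinc bridges the carbonyl oxygen and the C8′ ether oxygen, hydride enters past the small hydrogen on C8′, and the anti (erythro, 7′S,8′R) alcohol should result; aryl ester and aryl bromide are inert to this reagent.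

Step 6
Reactants: 10 vanillin
Product: 11 4-formyl-2-methoxyphenyl 2,2-dimethylpropanoate
Conditions: PivCl, Et3N, DMAP (cat.), CH2Cl2, 0 °C to rt
Reagents that add atoms: pivaloyl chloride, CC(C)(C)C(=O)Cl
Why: O-acylation; the pivalate makes the para oxygen of ring A a poor donor, which later protects C2 from ionisation and oxidation.

Step 7
Reactants: 12 (Z)-2-bromobut-2-ene; 13 2-(chloromethyl)-4,4,5,5-tetramethyl-1,3,2-dioxaborolane
Product: 16 4,4,5,5-tetramethyl-2-[(2Z)-2-methylbut-2-en-1-yl]-1,3,2-dioxaborolane, via (E)-but-2-en-2-yllithium 14 (not isolated), via lithium alkenyl(chloromethyl)boronate 15 (not isolated)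
Conditions: t-BuLi (2 equiv), Et2O, −78 °C; then 13, −78 °C to rt
Reagents that add atoms: none
Why: stereoretentive bromine–lithium exchange followed by Matteson homologation; the alkenyllithium adds to boron and the alkenyl group migrates to the CH2 carbon with loss of chloride and retention of alkene geometry, so CH2B ends cis to the terminal methyl.

Step 8
Reactants: 11 4-formyl-2-methoxyphenyl 2,2-dimethylpropanoate; 16 4,4,5,5-tetramethyl-2-[(2Z)-2-methylbut-2-en-1-yl]-1,3,2-dioxaborolane
Product: 17 4-[(1S,2R)-1-hydroxy-2,3-dimethylbut-3-en-1-yl]-2-methoxyphenyl 2,2-dimethylpropanoate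
Conditions: (S)-TRIP [(S)-3,3′-bis(2,4,6-triisopropylphenyl)-1,1′-binaphthalene-2,2′-diyl hydrogen phosphate] (5 mol %), 4 Å MS, toluene, −30 °C
Reagents that add atoms: none
Why: chiral phosphoric-acid-catalysed allylboration through a closed chair (Zimmerman–Traxler) transition state; the Z geometry of 16 puts its terminal methyl axial and gives the syn relation between C2–OH and C3–Me, and the (S)-acid, bound to a boronate oxygen and the formyl hydrogen, is expected to expose the Si face of the aldehyde, setting (1S,2R).

Step 9
Reactants: 17 4-[(1S,2R)-1-hydroxy-2,3-dimethylbut-3-en-1-yl]-2-methoxyphenyl 2,2-dimethylpropanoate; 9 4-[(1S,2R)-2-(4-bromo-2-methoxyphenoxy)-1-hydroxypropyl]-2-methoxyphenyl 2,2-dimethylpropanoate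
Product: 19 4-[(1S,2R,3R)-1-hydroxy-4-(4-{[(1S,2R)-1-hydroxy-1-(3-methoxy-4-pivaloyloxyphenyl)propan-2-yl]oxy}-3-methoxyphenyl)-2,3-dimethylbutyl]-2-methoxyphenyl 2,2-dimethylpropanoate, via bis(9-BBN) alkylborane 18 (not isolated)
Conditions: 9-BBN (2.5 equiv), THF, 0 °C to rt; then 9, Pd(OAc)2 (5 mol %), SPhos, K3PO4·H2O, THF, 60 °C
Reagents that add atoms: none
Why: hydroboration of the 1,1-disubstituted alkene under A(1,3)-strain control (allylic hydrogen eclipsing the double bond, borane entering anti to the large carbinol-bearing group) should set the C4 methyl anti to the C3 methyl; B-alkyl Suzuki–Miyaura coupling of the primary alkylborane with the aryl bromide on zerovalent palladium then forms the bond to ring B without touching any stereocentre.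

Step 10
Reactants: 19 4-[(1S,2R,3R)-1-hydroxy-4-(4-{[(1S,2R)-1-hydroxy-1-(3-methoxy-4-pivaloyloxyphenyl)propan-2-yl]oxy}-3-methoxyphenyl)-2,3-dimethylbutyl]-2-methoxyphenyl 2,2-dimethylpropanoate
Product: 21 4-[(2S,3R,4S,5S)-5-(4-{[(1S,2R)-1-hydroxy-1-(3-methoxy-4-pivaloyloxyphenyl)propan-2-yl]oxy}-3-methoxyphenyl)-3,4-dimethyloxolan-2-yl]-2-methoxyphenyl 2,2-dimethylpropanoate, via benzylic cation 20 (not isolated)
Conditions: DDQ (1.2 equiv), 2,6-dichloropyridine, 4 Å MS, CH2Cl2, 0 °C to rt
Reagents that add atoms: none
Why: Dehydrogenative benzylic C–H etherification (oxidative C–O cyclisation) with DDQ, the reaction type known for electron-rich alkylarenes bearing a pendant alcohol. DDQ forms a charge-transfer complex with ring B, the only electron-rich arene, and abstracts hydride from the C5 methylene; the cation 20 is stabilised as a para-quinoid oxocarbenium ion by the ether oxygen of ring B. The C2 hydroxyl closes the oxolane by 5-exo-trig attack on the exocyclic cationic carbon, and 2,6-dichloropyridine takes up the proton. C2, C3 and C4 are not touched and keep the configuration of 19; the new centre C5 is set by the ring, because ring B takes the face opposite the three cis substituents (ring A, C3-Me, C4-Me), the all-cis closure being destabilised by eclipsing with the C4 methyl and a 1,3-clash with ring A. The step is stereoconvergent: any all-cis ether that forms can re-ionise at C5 and return through 20 to the trans isomer, whereas C2 cannot ionise. Chemoselectivity rests on the pivalates, which make the para oxygens of rings A and C poor donors, so C2–H and C7′–H resist hydride abstraction and neither carbinol is oxidised to a ketone. Over-oxidation of 21 should be slow because its C5–H lies on the crowded face shared with both methyls and ring A, and it is further limited by using little more than one equivalent of oxidant, low temperature and exclusion of water.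

Step 11
Reactants: 21 4-[(2S,3R,4S,5S)-5-(4-{[(1S,2R)-1-hydroxy-1-(3-methoxy-4-pivaloyloxyphenyl)propan-2-yl]oxy}-3-methoxyphenyl)-3,4-dimethyloxolan-2-yl]-2-methoxyphenyl 2,2-dimethylpropanoate
Product: 22 4-[(2S,3R,4S,5S)-5-(4-{[(1S,2R)-1-hydroxy-1-(4-hydroxy-3-methoxyphenyl)propan-2-yl]oxy}-3-methoxyphenyl)-3,4-dimethyloxolan-2-yl]-2-methoxyphenol (CNP0171079.3)
Conditions: K2CO3, MeOH (degassed), rt; aq. NH4Cl
Reagents that add atoms: none
Why: methanolysis (transesterification) of the two aryl pivalates; mild base at room temperature does not ionise benzylic C–O bonds, so C2, C5 and C7′ should not epimerise.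

## Compound list

1 | 4-bromo-2-methoxyphenol | COc1cc(Br)ccc1O | starting material
2 | ethyl (S)-lactate | CCOC(=O)[C@H](C)O | starting material
3 | ethyl (2R)-2-(4-bromo-2-methoxyphenoxy)propanoate | COc1cc(Br)ccc1O[C@H](C)C(=O)OCC | intermediate
4 | (2R)-2-(4-bromo-2-methoxyphenoxy)-N-methoxy-N-methylpropanamide | COc1cc(Br)ccc1O[C@H](C)C(=O)N(C)OC | intermediate
5 | 4-iodo-2-methoxyphenol | COc1cc(I)ccc1O | starting material
6 | 4-iodo-2-methoxyphenyl 2,2-dimethylpropanoate | COc1cc(I)ccc1OC(=O)C(C)(C)C | intermediate
7 | [3-methoxy-4-(pivaloyloxy)phenyl]magnesium chloride (LiCl complex) | COc1cc([Mg]Cl)ccc1OC(=O)C(C)(C)C | intermediate (not isolated)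
8 | 4-[(2R)-2-(4-bromo-2-methoxyphenoxy)propanoyl]-2-methoxyphenyl 2,2-dimethylpropanoate | COc1cc(Br)ccc1O[C@H](C)C(=O)c1ccc(OC(=O)C(C)(C)C)c(OC)c1 | intermediate
9 | 4-[(1S,2R)-2-(4-bromo-2-methoxyphenoxy)-1-hydroxypropyl]-2-methoxyphenyl 2,2-dimethylpropanoate | COc1cc(Br)ccc1O[C@H](C)[C@@H](O)c1ccc(OC(=O)C(C)(C)C)c(OC)c1 | intermediate
10 | vanillin | COc1cc(C=O)ccc1O | starting material
11 | 4-formyl-2-methoxyphenyl 2,2-dimethylpropanoate | COc1cc(C=O)ccc1OC(=O)C(C)(C)C | intermediate
12 | (Z)-2-bromobut-2-ene | C/C=C(\Br)C | starting material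
13 | 2-(chloromethyl)-4,4,5,5-tetramethyl-1,3,2-dioxaborolane | ClCB1OC(C)(C)C(C)(C)O1 | starting material
14 | (E)-but-2-en-2-yllithium | C/C=C(\[Li])C | intermediate (not isolated)
15 | lithium [(E)-but-2-en-2-yl](chloromethyl)(pinacolato)borate | [Li+].C/C=C(\[B-]1(CCl)OC(C)(C)C(C)(C)O1)C | intermediate (not isolated)
16 | 4,4,5,5-tetramethyl-2-[(2Z)-2-methylbut-2-en-1-yl]-1,3,2-dioxaborolane | C/C=C(\CB1OC(C)(C)C(C)(C)O1)C | intermediate
17 | 4-[(1S,2R)-1-hydroxy-2,3-dimethylbut-3-en-1-yl]-2-methoxyphenyl 2,2-dimethylpropanoate | COc1cc([C@@H](O)[C@H](C)C(C)=C)ccc1OC(=O)C(C)(C)C | intermediate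
18 | 4-[(1S,2R,3R)-1-(9-borabicyclo[3.3.1]nonan-9-yloxy)-4-(9-borabicyclo[3.3.1]nonan-9-yl)-2,3-dimethylbutyl]-2-methoxyphenyl 2,2-dimethylpropanoate | COc1cc([C@@H](OB2C3CCCC2CCC3)[C@H](C)[C@H](C)CB2C3CCCC2CCC3)ccc1OC(=O)C(C)(C)C | intermediate (not isolated)
19 | 4-[(1S,2R,3R)-1-hydroxy-4-(4-{[(1S,2R)-1-hydroxy-1-(3-methoxy-4-pivaloyloxyphenyl)propan-2-yl]oxy}-3-methoxyphenyl)-2,3-dimethylbutyl]-2-methoxyphenyl 2,2-dimethylpropanoate | COc1cc([C@@H](O)[C@H](C)[C@H](C)Cc2ccc(O[C@H](C)[C@@H](O)c3ccc(OC(=O)C(C)(C)C)c(OC)c3)c(OC)c2)ccc1OC(=O)C(C)(C)C | intermediate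
20 | C5 benzylic cation of 19 (para-quinoid oxocarbenium ion on ring B) | COc1cc([C@@H](O)[C@H](C)[C@H](C)[CH+]c2ccc(O[C@H](C)[C@@H](O)c3ccc(OC(=O)C(C)(C)C)c(OC)c3)c(OC)c2)ccc1OC(=O)C(C)(C)C | intermediate (not isolated)
21 | 4-[(2S,3R,4S,5S)-5-(4-{[(1S,2R)-1-hydroxy-1-(3-methoxy-4-pivaloyloxyphenyl)propan-2-yl]oxy}-3-methoxyphenyl)-3,4-dimethyloxolan-2-yl]-2-methoxyphenyl 2,2-dimethylpropanoate | COc1cc([C@H]2O[C@H](c3ccc(O[C@H](C)[C@@H](O)c4ccc(OC(=O)C(C)(C)C)c(OC)c4)c(OC)c3)[C@@H](C)[C@H]2C)ccc1OC(=O)C(C)(C)C | intermediate
22 | 4-[(2S,3R,4S,5S)-5-(4-{[(1S,2R)-1-hydroxy-1-(4-hydroxy-3-methoxyphenyl)propan-2-yl]oxy}-3-methoxyphenyl)-3,4-dimethyloxolan-2-yl]-2-methoxyphenol | COc1cc([C@H]2O[C@H](c3ccc(O[C@H](C)[C@@H](O)c4ccc(O)c(OC)c4)c(OC)c3)[C@@H](C)[C@H]2C)ccc1O | target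

## Step count and risk

Total step count: 11. Longest linear sequence: 7 steps (steps 1, 2, 4, 5, 9, 10, 11).

**Step 10 (key step).** The most likely failures are two. First, a second hydride abstraction from C5 of the product, leading on to ring-opened ketone or furan, because a benzylic ether is intrinsically easier to oxidise than the alkylarene it came from. Second, Friedel–Crafts capture of the cation by ring A at the position para to its methoxy group, giving an aryltetralin. Fallback, setting out from 19 and returning at 21: the over-oxidation is carried through deliberately. Excess DDQ in wet, buffered CH2Cl2 should take 19 to the cyclic hemiketal F1 (in equilibrium with its open hydroxy ketone). Ionic reduction of its oxocarbenium ion (Et3SiH, BF3·OEt2, CH2Cl2, −78 °C) should deliver hydride anti to the three cis substituents and give the all-cis oxolane F2. A separate Lewis-acid epimerisation at C5 (BF3·OEt2, CH2Cl2, −20 °C), possible only at the ring-B carbon because ring A is acylated, should then give 21.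

**Step 9.** Facial selectivity in the hydroboration may be insufficient, because the allylic centre distinguishes the two alkene faces only by methyl versus the carbinol-bearing carbon. Transmetallation of the β-branched alkylborane may be slow, and the aqueous base may slowly hydrolyse the aryl pivalates. Fallback, from 17 back to 19: hydroboration with oxidative work-up (9-BBN; NaBO3) gives the 1,4-diol F3, at which stage C4 epimers can be removed. Selective iodination of the primary hydroxyl (I2, PPh3, imidazole) gives the iodide F4. A nickel-catalysed reductive cross-electrophile coupling with 9 (NiBr2·glyme, 4,4′-di-tert-butyl-2,2′-bipyridine, Zn, DMA) forms the same bond under base-free conditions.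

**Step 8.** The 2,3-disubstituted allylboronate is more hindered than the crotyl reagents for which the catalyst is established. A slower catalysed pathway would let the uncatalysed background reaction erode enantioselectivity. Fallback, from 11 back to 17, using auxiliary control: boron-mediated Evans syn-aldol reaction of 11 with (S)-4-benzyl-3-propanoyl-1,3-oxazolidin-2-one (Bu2BOTf, i-Pr2NEt) gives the aldol adduct F5. Transamidation (MeNH(OMe)·HCl, AlMe3, −10 °C) gives the Weinreb amide F6. MeMgBr at low temperature gives the methyl ketone F7. Takai–Lombardo methylenation (Zn, CH2Br2, TiCl4), which spares esters, gives 17.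

**Step 5.** Chelation may be weak, since an aryl ether oxygen is a poor donor. Felkin-type attack would then compete and lower the erythro selectivity. Fallback, from 3 back to 9, exchanging the roles of hydride and aryl so that the non-chelated pathway becomes the desired one: 3 is reduced to the aldehyde F8 (i-Bu2AlH, CH2Cl2, −78 °C). Grignard 7 is transmetallated with ClTi(OiPr)3 to the aryltitanium F9. Its Felkin–Anh addition to F8, with the aryloxy group anti to the incoming aryl, should give the anti alcohol 9 directly.

## Further compounds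

F1 | step 10 | 4-[(2S,3R,4S)-5-hydroxy-5-(4-{[(1S,2R)-1-hydroxy-1-(3-methoxy-4-pivaloyloxyphenyl)propan-2-yl]oxy}-3-methoxyphenyl)-3,4-dimethyloxolan-2-yl]-2-methoxyphenyl 2,2-dimethylpropanoate (anomeric mixture) | COc1cc([C@H]2OC(O)(c3ccc(O[C@H](C)[C@@H](O)c4ccc(OC(=O)C(C)(C)C)c(OC)c4)c(OC)c3)[C@@H](C)[C@H]2C)ccc1OC(=O)C(C)(C)C
F2 | step 10 | 4-[(2S,3R,4S,5R)-5-(4-{[(1S,2R)-1-hydroxy-1-(3-methoxy-4-pivaloyloxyphenyl)propan-2-yl]oxy}-3-methoxyphenyl)-3,4-dimethyloxolan-2-yl]-2-methoxyphenyl 2,2-dimethylpropanoate (all-cis) | COc1cc([C@H]2O[C@@H](c3ccc(O[C@H](C)[C@@H](O)c4ccc(OC(=O)C(C)(C)C)c(OC)c4)c(OC)c3)[C@@H](C)[C@H]2C)ccc1OC(=O)C(C)(C)C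
F3 | step 9 | 4-[(1S,2R,3S)-1,4-dihydroxy-2,3-dimethylbutyl]-2-methoxyphenyl 2,2-dimethylpropanoate | COc1cc([C@@H](O)[C@H](C)[C@H](C)CO)ccc1OC(=O)C(C)(C)C
F4 | step 9 | 4-[(1S,2R,3S)-1-hydroxy-4-iodo-2,3-dimethylbutyl]-2-methoxyphenyl 2,2-dimethylpropanoate | COc1cc([C@@H](O)[C@H](C)[C@H](C)CI)ccc1OC(=O)C(C)(C)C
F5 | step 8 | 4-{(1S,2S)-3-[(4S)-4-benzyl-2-oxo-1,3-oxazolidin-3-yl]-1-hydroxy-2-methyl-3-oxopropyl}-2-methoxyphenyl 2,2-dimethylpropanoate | COc1cc([C@@H](O)[C@H](C)C(=O)N2C(=O)OC[C@@H]2Cc3ccccc3)ccc1OC(=O)C(C)(C)C
F6 | step 8 | 4-{(1S,2S)-1-hydroxy-3-[methoxy(methyl)amino]-2-methyl-3-oxopropyl}-2-methoxyphenyl 2,2-dimethylpropanoate | COc1cc([C@@H](O)[C@H](C)C(=O)N(C)OC)ccc1OC(=O)C(C)(C)C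
F7 | step 8 | 4-[(1S,2S)-1-hydroxy-2-methyl-3-oxobutyl]-2-methoxyphenyl 2,2-dimethylpropanoate | COc1cc([C@@H](O)[C@H](C)C(C)=O)ccc1OC(=O)C(C)(C)C
F8 | step 5 | (2R)-2-(4-bromo-2-methoxyphenoxy)propanal | COc1cc(Br)ccc1O[C@H](C)C=O
F9 | step 5 | [3-methoxy-4-(pivaloyloxy)phenyl]tri(propan-2-yloxy)titanium | COc1cc([Ti](OC(C)C)(OC(C)C)OC(C)C)ccc1OC(=O)C(C)(C)C
A1 | alternative 1 | (3R,4S,5S)-5-[4-(benzyloxy)-3-methoxyphenyl]-3,4-dimethyloxolan-2-one | O=C1O[C@H](c2ccc(OCc3ccccc3)c(OC)c2)[C@@H](C)[C@H]1C
A2 | alternative 1 | (3R,4S,5S)-5-[4-(benzyloxy)-3-methoxyphenyl]-2-{4-[tert-butyl(dimethyl)silyl]oxy-3-methoxyphenyl}-3,4-dimethyloxolan-2-ol (anomeric mixture) | COc1cc(C2(O)O[C@H](c3ccc(OCc4ccccc4)c(OC)c3)[C@@H](C)[C@H]2C)ccc1O[Si](C)(C)C(C)(C)C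
A3 | alternative 1 | tert-butyl{4-[(2S,3R,4S,5S)-5-(4-benzyloxy-3-methoxyphenyl)-3,4-dimethyloxolan-2-yl]-2-methoxyphenoxy}dimethylsilane | COc1cc([C@H]2O[C@H](c3ccc(OCc4ccccc4)c(OC)c3)[C@@H](C)[C@H]2C)ccc1O[Si](C)(C)C(C)(C)C
A4 | alternative 2 | 4-[5-(4-{[(1S,2R)-1-hydroxy-1-(3-methoxy-4-pivaloyloxyphenyl)propan-2-yl]oxy}-3-methoxyphenyl)-3,4-dimethylfuran-2-yl]-2-methoxyphenyl 2,2-dimethylpropanoate | Cc1c(-c2ccc(OC(=O)C(C)(C)C)c(OC)c2)oc(-c2ccc(O[C@H](C)[C@@H](O)c3ccc(OC(=O)C(C)(C)C)c(OC)c3)c(OC)c2)c1C
A5 | alternative 2 | all-cis oxolane, (2S,3R,4S,5R) isomer of 21 | COc1cc([C@H]2O[C@@H](c3ccc(O[C@H](C)[C@@H](O)c4ccc(OC(=O)C(C)(C)C)c(OC)c4)c(OC)c3)[C@@H](C)[C@H]2C)ccc1OC(=O)C(C)(C)C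
A6 | alternative 3 | 4-[(2S,3S)-3-(4-{[(1S,2R)-1-hydroxy-1-(3-methoxy-4-pivaloyloxyphenyl)propan-2-yl]oxy}-3-methoxyphenyl)oxiran-2-yl]-2-methoxyphenyl 2,2-dimethylpropanoate (trans epoxide) | COc1cc([C@@H]2O[C@H]2c2ccc(O[C@H](C)[C@@H](O)c3ccc(OC(=O)C(C)(C)C)c(OC)c3)c(OC)c2)ccc1OC(=O)C(C)(C)C
A7 | alternative 3 | diaryl carbonyl ylide from C–C cleavage of A6 | COc1cc([CH-][O+]=Cc2ccc(O[C@H](C)[C@@H](O)c3ccc(OC(=O)C(C)(C)C)c(OC)c3)c(OC)c2)ccc1OC(=O)C(C)(C)C
A8 | alternative 3 | (Z)-but-2-ene | C/C=C\C
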